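- The product showed me how far the left-handed substrate had gone, so I began there, with the south-east run.

all flasks: gas 200 mM (held); precatalyst 0.40 mM
- south-east: left-handed substrate 0.40 M; right-handed substrate 0.40 M; run made earlier
- flask: left-handed substrate 0.80 M; right-handed substrate 0.80 M; time 30 min

south-east run (percent of the left-handed substrate and right-handed substrate together charged)

| time / min | left-handed substrate / % | right-handed substrate / % | left-handed product / % |
|---|---|---|---|
| 0.833 | 49.1 | 49.3 | 0.5 |
| 2.00 | 46.7 | 49.3 | 3.8 |
| 4.00 | 38.9 | 49.8 | 10.8 |
| 6.00 | 30.9 | 50.1 | 19.4 |

(scatter of a reading: 0.3 percentage points)

- free catalyst is single-handed; left-handed substrate and right-handed substrate are mirror images of each other, charged as a racemate, each of them at the stated concentration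
- at the start none of coupling partner is dissolved
- steps thought possible: free catalyst + right-handed substrate <-> catalyst intermediate B; coupling partner + catalyst intermediate A -> free catalyst + left-handed product; gas <-> coupling partner; free catalyst + left-handed substrate <-> catalyst intermediate A; precatalyst -> free catalyst; 2 free catalyst <-> resting dimer; coupling partner + catalyst intermediate B -> free catalyst + right-handed product
- an excess is the difference of the two amounts in percent of their sum
- an excess is below zero if the other one leads

* part of the left-handed substrate and right-handed substrate charged together that has reacted at 30 min
* excess of left-handed product over right-handed product in the product at 30 min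
* excess of right-handed substrate over left-handed substrate among what is left of the two at 30 min

- First instants: south-east held 0.5% left-handed product after 0.833 min, and the gain per minute then grew.
- Middle: I took the gain between the last two readings and kept it as the same amount per minute. That came to 64.5% of the flask's charge in 30 min, more than its left-handed part of 0.5. So I expected the flask to reach its end stage in time.
- The measure: I divided the ln of the part of left-handed substrate left by the ln of the part of right-handed substrate left, each of its own charge. This is the selectivity factor. A catalyst with no preference gives 1, the zero of my scale.
- In the steps listed, both substrates take the same free catalyst and the same coupling partner, so their amounts cancel from the ratio.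
- South-east had 30.9% left-handed substrate at its last reading. I took its lowest right-handed reading, 49.3%, as what was left of the right-handed substrate. That gave 34.1, an estimate from scattered readings that I called my selectivity floor.
- End: the two substrates react equally fast once the left-handed part left is the inverse of the factor, here 2.93%. At the floor, 90.2% of the right-handed substrate then remains.
- So I committed to c up to about 53.4%, eS about 93.7% or more, and eP about 81.6% or more.
- The forecast said c 45% (36% to 50%), eP 97% (90% to 99.5%) and eS 80% (55% to 98%), with “selectivity probably above 50”. Its c and eS were lower than mine.
- The flask gave c 52.4%, eP 89.7% and eS 98.5%.

    free catalyst + right-handed substrate ⇌ catalyst intermediate B (K = 1.60 M⁻¹, k = 27.0 M⁻¹ s⁻¹)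
    coupling partner + catalyst intermediate A → free catalyst + left-handed product (k = 170 M⁻¹ s⁻¹)
    gas ⇌ coupling partner, rate k3*(csat - [coupling partner]) (kL = 0.190 s⁻¹)
    free catalyst + left-handed substrate ⇌ catalyst intermediate A (K = 1.60 M⁻¹, k = 700 M⁻¹ s⁻¹)
    precatalyst → free catalyst (k = 0.00140 s⁻¹)
    2 free catalyst ⇌ resting dimer, settled at all times (K = 17000 M⁻¹)
    coupling partner + catalyst intermediate B → free catalyst + right-handed product (k = 1.80 M⁻¹ s⁻¹)

- At 30 min the flask held 0.69% of its left-handed charge and 95% of its right-handed charge unbound. My ratio made that 89.4, higher than the floor. A neighbouring flask had 1.0 × 10⁻⁴ M of precatalyst, a quarter of the flask's. That neighbour held 20% of its left-handed charge and 98% of its right-handed charge at the same time, and the ratio there gave 89.3, also higher than the floor.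

All runs are simulated for an exercise; noise was put on by code.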